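**Remarks on the chemistry (assumptions)**

- The acyl chain of the given SMILES is read as 36 carbons (35 sp3 carbons plus the ester carbonyl), so the target is 2-(4-hydroxyphenyl)ethyl hexatriacontanoate, C44H80O3. It has no stereocentre and no stereogenic double bond, so the achiral compound is itself "the single enantiomer given" and no step has to control configuration.
- Compounds 1, 2 and 5 are taken as purchased. Compound 1 must be a homologue-free grade (no C16 acid).
- Numbering used throughout: 1 octadecanoic acid (stearic acid); 2 20-(tert-butoxy)-20-oxoicosanoic acid; 3 tert-butyl hexatriacontanoate; 4 hexatriacontanoic acid; 5 tyrosol; 6 target.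
- Locants of 6: acyl chain C1 (ester C=O) to C36 (CH3); alcohol part C1′ (OCH2) and C2′ (ArCH2); ring C1″–C6″ with OH on C4″.

## Analysis of the target

Compound 6 is the ester of the saturated, unbranched C36 fatty acid with the primary hydroxyl of tyrosol. Its chain runs from C1 (ester carbonyl) to C36 (CH3) with 34 methylene groups (C2–C35), and is joined through oxygen to C1′H2–C2′H2 and one para-disubstituted benzene ring (C1″–C6″) with a free phenolic OH on C4″. There is no stereocentre and no ring other than the benzene ring, so nothing stereochemical has to be set. The sensitive groups are the free phenol (easily oxidised, and as phenoxide a competing acyl acceptor) and the ester (cleaved or transacylated by base). The difficulty lies in the chain, not the functional groups: the C36 acid is not a commodity, whereas even-numbered acids and diacid half-esters up to about C22 are. Between C1 and C36 there is no functional group, so every polar C–C bond formation inside the chain leaves a group (alkene, alkyne, carbinol, ketone) that has to be erased afterwards. Homologues that differ by one or two CH2 groups cannot be separated from a C36 wax, so the chain length must follow from the construction and from homologue-pure building blocks; the low solubility of all C36 compounds in cold solvents adds a practical burden. The feature the strategy exploits is the C19–C20 bond in the middle of the polymethylene chain: two unactivated methylene carbons, flanked by C2–C18 on one side and C21–C36 on the other. Cutting there gives a C17 alkyl fragment and an ester-terminated C19 alkyl fragment, each of which is a commodity carboxylic acid minus its carboxyl carbon. This is the case for an anodic decarboxylative radical coupling, which joins two carbons of like polarity and leaves no trace.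

## Retrosynthetic reasoning

**6 ⇒ 4 + 5 (acyl C1–O bond).** This is the only heteroatom bond of the skeleton, and it is cut first in the retrosynthetic direction so that it is formed last. The phenol ring of 5 is oxidised well below the potential at which carboxylates are discharged, so it must not be present during the electrochemical step. Forming the ester last also makes a protecting group on the C4″ oxygen unnecessary. The forward reaction has to acylate the aliphatic hydroxyl at C1′ and leave the phenol alone; an equilibrium acid-catalysed (Fischer) esterification does this by nucleophilicity and by ester stability.

**4 ⇒ 3 (O–tert-butyl bond).** The carboxyl group at C1 has to pass through the key step as a non-electroactive ester, because a free carboxyl at C1 would be discharged at the anode like the other one. The tert-butyl ester is chosen because it comes with purchased 2, is inert at the anode and in buffered alcohol, and is removed by acid alone. That avoids saponification and the intractable soaps of a C36 acid. The isolated acid 4 is also a crystalline purification point.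

**3 ⇒ 1 + 2 (C19–C20 bond, key disconnection).** The cut is made between C19 and C20. C20 of 3 is the former α-carbon (C2) of 1, and C19 of 3 is the former C19 of 2, the carbon α to its free carboxyl group. Both partners are carboxylic acids, so the two carbons have the same polarity and can only be joined as radicals after decarboxylation. Kolbe logic would allow a cut at almost any bond from C3 to C35, but C19–C20 is the one at which both halves are bulk chemicals: the cheapest long-chain fatty acid and the C20 diacid half-ester produced as a side-chain building block for lipidated peptide drugs. Cuts elsewhere would need odd-chain or rare acids. A symmetric homo-coupling is not possible because the two chain ends differ (CH3 versus ester). The gain is the complete, correctly terminated C36 skeleton in one operation from two purchased compounds, with current as the only redox reagent and no auxiliary functional group to erase. The forward reaction has to generate both primary radicals at the same anode, favour cross- over homo-coupling, avoid over-oxidation of the radicals to cations, and leave the ester of 2 untouched.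

## Alternatives that were turned down

**Alternative 1:** The textbook route treats the ester C1–O bond as the strategic cut (4 + 5) and assembles 4 by a Wittig olefination across C18=C19. Forward: 18-bromooctadecanoic acid A1 is converted into (17-carboxyheptadecyl)triphenylphosphonium bromide A2, whose ylide is condensed with octadecanal A3 to give (Z)-hexatriacont-18-enoic acid A4; hydrogenation gives 4, and esterification with 5 gives 6. Turned down because the ester bond is trivial and does not address the chain, which is the real problem. A1 and A3 are costly speciality chemicals, and A3 is an air-sensitive, self-condensing aldehyde. The carboxylate-ylide of A2 is a poorly soluble dianion. The sequence needs four operations, builds a C=C bond in A4 only to erase it, and leaves phosphine oxide to be separated from a wax.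

**Alternative 2:** A polar sp3–sp3 cross-coupling at the C18–C19 bond of 3. Forward: copper-catalysed Kumada-type coupling of octadecylmagnesium bromide A5 with tert-butyl 18-bromooctadecanoate A6 gives 3, then on as in the main route. Turned down as the main line because a nucleophile/electrophile union needs the two halves in different oxidation states. A6 is not an article of commerce and would have to be made from a desymmetrised C18 diacid by reduction and bromination, so the way to the precursor costs more steps than the key step saves. A5 is a waxy reagent of limited solubility in cold ethers, and its homo-coupling would give an ester-free C36 by-product that co-crystallises with the product. The chemistry is reliable, so a variant of it is kept as the fallback for the key step.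

**Alternative 3:** An olefin cross-metathesis that makes C13=C14, followed by hydrogenation. Forward: erucic acid A7 is esterified with 5 to give 2-(4-hydroxyphenyl)ethyl (Z)-docos-13-enoate A8; ruthenium-carbene-catalysed cross-metathesis with 1-tetracosene A9 gives 2-(4-hydroxyphenyl)ethyl (E)-hexatriacont-13-enoate A10; hydrogenation gives 6. Turned down because both olefins are electronically and sterically unbiased, so the metathesis is statistical and self-metathesis competes. More seriously, ruthenium hydride species migrate double bonds before metathesis and would produce C35 and C37 homologues that cannot be removed from a C36 wax. A9 is sold mainly as a technical α-olefin cut, which worsens this. The route is no shorter (three steps) and again installs an alkene only to hydrogenate it.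

Key step: step 1

## Route

Step 1
Reactants: 1 octadecanoic acid (stearic acid, homologue-free, 4 equiv); 2 20-(tert-butoxy)-20-oxoicosanoic acid (mono-tert-butyl icosanedioate, 1 equiv)
Product: 3 tert-butyl hexatriacontanoate
Conditions: undivided cell, smooth Pt anode, Pt cathode, KOH (0.1 equiv per CO2H), MeOH–cyclohexane 3:1, 50 °C, constant current ca. 0.2 A cm⁻², until pH ca. 8 (ca. 1.3 F per mol CO2H); cool, filter, SiO2 (hexane → hexane/toluene)
Reagents that add atoms: none
Why: Mixed (crossed) Kolbe electrolysis, the anodic decarboxylative radical coupling long used to extend fatty acids with half-esters of α,ω-diacids, forms the C19–C20 bond of 3. At the smooth Pt anode above ca. 2.1 V the carboxylates of 1 and 2 form an adsorbed layer, are oxidised by one electron each and lose CO2 at once, giving the primary C17 alkyl radical from 1 and the primary, ester-terminated C19 alkyl radical from 2 at high surface concentration. These unstabilised primary radicals couple at close to diffusion-controlled rates, while high current density, a weakly acidic medium (only 10 % neutralisation) and the absence of α-substituents disfavour the second electron transfer to carbocations (Hofer–Moest path). The selectivity needed is cross- over homo-coupling, which is statistical because the two radicals are equally reactive; the fourfold excess of cheap 1 means that, on statistical grounds, about four of five radicals from 2 should meet a radical from 1. The three coupling products carry no, one and two ester groups, so 3 should separate cleanly on silica after the ester-free hydrocarbon has largely crystallised from the cooled mixture. The tert-butyl ester is not electroactive, sits 18 methylene groups from the radical centre and survives the buffered alcohol, and cyclohexane keeps the waxy products in solution and off the anode. No ring is closed and no stereocentre is formed. Chain length is fixed solely by the two acids, which is why homologue-free 1 is specified.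

Step 2
Reactants: 3 tert-butyl hexatriacontanoate
Product: 4 hexatriacontanoic acid
Conditions: TFA–CHCl3 1:3, 50 °C; evaporate; recrystallise (toluene)
Reagents that add atoms: none
Why: Acidolysis of a tert-butyl ester by alkyl–oxygen cleavage (AAL1, loss of the tert-butyl cation as isobutene) is specific for this group and needs no base, so no C36 soap is formed; warm chloroform keeps the wax dissolved, and crystallisation of 4 removes neutral impurities carried from step 1.

Step 3
Reactants: 4 hexatriacontanoic acid; 5 tyrosol (2-(4-hydroxyphenyl)ethanol, 3 equiv)
Product: 6 2-(4-hydroxyphenyl)ethyl hexatriacontanoate
Conditions: TsOH·H2O (5 mol %), toluene, reflux, Dean–Stark; wash hot with water, cool; recrystallise (EtOAc)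
Reagents that add atoms: none
Why: Fischer esterification under equilibrium acid catalysis acylates the primary aliphatic hydroxyl at C1′, whereas aryl esters are disfavoured (the phenol is a poor nucleophile and a good leaving group), so the C4″ phenol should stay free without protection. Excess 5 and azeotropic removal of water drive the conversion, and refluxing toluene keeps 4 and 6 in solution.

## Compound list

1 | octadecanoic acid (stearic acid) | CCCCCCCCCCCCCCCCCC(=O)O | starting material
2 | 20-(tert-butoxy)-20-oxoicosanoic acid (mono-tert-butyl icosanedioate) | CC(C)(C)OC(=O)CCCCCCCCCCCCCCCCCCC(=O)O | starting material
3 | tert-butyl hexatriacontanoate | CCCCCCCCCCCCCCCCCCCCCCCCCCCCCCCCCCCC(=O)OC(C)(C)C | intermediate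
4 | hexatriacontanoic acid | CCCCCCCCCCCCCCCCCCCCCCCCCCCCCCCCCCCC(=O)O | intermediate
5 | tyrosol, 2-(4-hydroxyphenyl)ethanol | OCCc1ccc(O)cc1 | starting material
6 | 2-(4-hydroxyphenyl)ethyl hexatriacontanoate (achiral) | CCCCCCCCCCCCCCCCCCCCCCCCCCCCCCCCCCCC(=O)OCCc1ccc(O)cc1 | target

## Step count and risk

Total step count: 3. Longest linear sequence: 3 steps (2 → 3 → 4 → 6; 1 and 5 are bought and enter in steps 1 and 3).

**Step 1 (key step).** The most likely failure is fouling of the anode by a film of the waxy coupling products. This raises the cell voltage, lowers the radical concentration at the surface and shifts the reaction towards the two-electron (Hofer–Moest) path with solvent capture and elimination. Statistical homo-coupling of the radicals from 2 and radical disproportionation lower the amount of cross-product further. Co-coupling of homologous acids would contaminate the chain length if 1 is not homologue-free. The fallback builds the same chain by polar chemistry, sets out from 2 and comes back at 3. The free carboxyl group of 2 is reduced chemoselectively with borane–dimethyl sulfide (THF, 0 °C to rt; the tert-butyl ester is not touched) to tert-butyl 20-hydroxyicosanoate F1. Appel bromination (CBr4, PPh3, CH2Cl2) gives tert-butyl 20-bromoicosanoate F2. Copper-catalysed sp3–sp3 Kumada-type coupling (Li2CuCl4 cat., THF–NMP, 0 °C) of F2 with hexadecylmagnesium bromide F3, prepared from commercial cetyl bromide and magnesium, forms the C20–C21 bond and should give 3; the hindered ester resists the Grignard reagent under these conditions.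

**Step 3.** Esterification may stop short because a sparingly soluble acid approaches equilibrium slowly. Acid-catalysed self-condensation of excess 5 (ether formation, ring alkylation) and slow acylation of the phenol on prolonged heating are the other risks. The fallback sets out from 4 and comes back at 6, and replaces chemoselectivity by protection. Compound 4 is coupled with purchased 2-[4-(benzyloxy)phenyl]ethanol F5 using N,N′-diisopropylcarbodiimide and catalytic DMAP (toluene–CH2Cl2, 40 °C) to give 2-[4-(benzyloxy)phenyl]ethyl hexatriacontanoate F6. Hydrogenolysis of the benzyl ether (H2, Pd/C, THF–EtOAc, 40 °C) should then give 6; the alkyl ester and the ring are not affected.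

**Step 2.** Acidolysis may be incomplete if the wax is not fully in solution, and material may be lost in the crystallisation of a compound that is poorly soluble when cold. The fallback sets out from 3 and comes back at 4, and goes through an acyl chloride instead of a proton-catalysed cleavage. Thionyl chloride, which converts tert-butyl esters directly into acid chlorides while other esters are inert, should give hexatriacontanoyl chloride F4 (toluene, 40 °C). Hydrolysis in warm aqueous THF gives 4. If step 3 also needs its fallback, F4 can be used directly to acylate F5.

## Further compounds

F1 | step 1 | tert-butyl 20-hydroxyicosanoate | CC(C)(C)OC(=O)CCCCCCCCCCCCCCCCCCCO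
F2 | step 1 | tert-butyl 20-bromoicosanoate | CC(C)(C)OC(=O)CCCCCCCCCCCCCCCCCCCBr
F3 | step 1 | hexadecylmagnesium bromide | CCCCCCCCCCCCCCCC[Mg]Br
F4 | step 2 | hexatriacontanoyl chloride | CCCCCCCCCCCCCCCCCCCCCCCCCCCCCCCCCCCC(=O)Cl
F5 | step 3 | 2-[4-(benzyloxy)phenyl]ethanol (purchased) | OCCc1ccc(OCc2ccccc2)cc1
F6 | step 3 | 2-[4-(benzyloxy)phenyl]ethyl hexatriacontanoate | CCCCCCCCCCCCCCCCCCCCCCCCCCCCCCCCCCCC(=O)OCCc1ccc(OCc2ccccc2)cc1
A1 | alternative 1 | 18-bromooctadecanoic acid | OC(=O)CCCCCCCCCCCCCCCCCBr
A2 | alternative 1 | (17-carboxyheptadecyl)triphenylphosphonium bromide | OC(=O)CCCCCCCCCCCCCCCCC[P+](c1ccccc1)(c1ccccc1)c1ccccc1.[Br-]
A3 | alternative 1 | octadecanal | CCCCCCCCCCCCCCCCCC=O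
A4 | alternative 1 | (Z)-hexatriacont-18-enoic acid | CCCCCCCCCCCCCCCCC/C=C\CCCCCCCCCCCCCCCCC(=O)O
A5 | alternative 2 | octadecylmagnesium bromide | CCCCCCCCCCCCCCCCCC[Mg]Br
A6 | alternative 2 | tert-butyl 18-bromooctadecanoate | CC(C)(C)OC(=O)CCCCCCCCCCCCCCCCCBr
A7 | alternative 3 | erucic acid, (Z)-docos-13-enoic acid | CCCCCCCC/C=C\CCCCCCCCCCCC(=O)O
A8 | alternative 3 | 2-(4-hydroxyphenyl)ethyl (Z)-docos-13-enoate | CCCCCCCC/C=C\CCCCCCCCCCCC(=O)OCCc1ccc(O)cc1
A9 | alternative 3 | 1-tetracosene | C=CCCCCCCCCCCCCCCCCCCCCCC
A10 | alternative 3 | 2-(4-hydroxyphenyl)ethyl (E)-hexatriacont-13-enoate | CCCCCCCCCCCCCCCCCCCCCC/C=C/CCCCCCCCCCCC(=O)OCCc1ccc(O)cc1
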